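**Retrosynthetic overview**

1. The C9–O ester bond and the C10–O bond are made last, in one flask: hydroxyl-directed epoxidation of a C1 tertiary allylic alcohol, then opening of the epoxide at C9 by angelic acid. This sets C9 and C10 from C1.
2. The exocyclic C4=C15 methylene is carried as CH2SPh and unmasked by sulfoxide elimination only after ring-closing metathesis (C9=C10) has closed the seven-membered ring. If the methylene were present during metathesis, closure onto it to a six-membered ring would compete.
3. C1 is set by isopropenylcerium addition to a trans-2,3-disubstituted cyclopentanone, anti to the C5 side chain, followed by oxidation at C6.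
4. That cyclopentanone comes from asymmetric CuH reduction of a 3-substituted cyclopentenone (sets C4, a relay centre later destroyed) and Mukaiyama aldol with an Evans-derived aldehyde (C7).
5. Ring order: the five-membered ring is present from the start (cyclopentenone); the seven-membered ring is formed second.

Convention: locants C1–C15 are those of the guaiane skeleton (C1 and C5 ring fusion, C2–C4 rest of the five-membered ring, C6–C10 rest of the seven-membered ring, C14 the methyl on C10, C15 the carbon on C4).

Assumption: (R)-p-tol-BINAP is taken to give the (R)-configured C4 centre in the CuH reduction of step 5; if the sense is opposite, the (S)-ligand is used.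

**Step 1**
Reactants: 1 (R)-4-benzyl-3-(3-methylbutanoyl)oxazolidin-2-one; 2 allyl bromide
Product: 3 (4R)-4-benzyl-3-[(2R)-2-isopropylpent-4-enoyl]oxazolidin-2-one
Conditions: NaN(SiMe3)2 (1.1 equiv), THF, −78 °C; then 2 (3 equiv), −78 → −40 °C
Reagents that add atoms: none
Why: Evans asymmetric alkylation: the chelated Z-sodium enolate is shielded on one face by the benzyl group, so allyl bromide adds to the other face and sets the (R)-centre that becomes C7.

**Step 2**
Reactants: 3 (4R)-4-benzyl-3-[(2R)-2-isopropylpent-4-enoyl]oxazolidin-2-one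
Product: 4 (R)-2-isopropylpent-4-en-1-ol
Conditions: LiBH4 (1.2 equiv), H2O (1.2 equiv), Et2O, 0 °C
Reagents that add atoms: none
Why: Reductive cleavage of the N-acyl oxazolidinone gives the primary alcohol without touching C7 and returns the auxiliary.

**Step 3**
Reactants: 4 (R)-2-isopropylpent-4-en-1-ol
Product: 5 (R)-2-isopropylpent-4-enal
Conditions: Dess–Martin periodinane (1.2 equiv), CH2Cl2, 0 → 25 °C; used at once as a solution
Reagents that add atoms: none
Why: Dess–Martin oxidation of a primary alcohol under non-basic conditions gives the α-branched aldehyde without epimerisation.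

**Step 4**
Reactants: 6 3-ethoxycyclopent-2-en-1-one; 7 thioanisole
Product: 10 3-[(phenylthio)methyl]cyclopent-2-en-1-one, via (phenylthio)methyllithium 8 (not isolated), via lithium alkoxide adduct 9 (not isolated)
Conditions: 7, n-BuLi, DABCO, THF, 0 °C; then 6, −78 → 0 °C; then 1 M HCl, 25 °C
Reagents that add atoms: water, O
Why: Stork–Danheiser transposition: the sulfur-stabilised organolithium adds 1,2 to the vinylogous ester and acid hydrolysis/dehydration gives the 3-substituted enone, whose thioether is a metathesis-inert mask for the C15 methylene.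

**Step 5**
Reactants: 10 3-[(phenylthio)methyl]cyclopent-2-en-1-one; 5 (R)-2-isopropylpent-4-enal
Product: 12 (2R,3R)-2-[(2R)-1-hydroxy-2-isopropylpent-4-en-1-yl]-3-[(phenylthio)methyl]cyclopentan-1-one (both carbinol epimers), via silyl enol ether 11 (not isolated)
Conditions: CuCl (5 mol %), NaOt-Bu (5 mol %), (R)-p-tol-BINAP (5 mol %), (EtO)2MeSiH (1.3 equiv), toluene, −20 → 0 °C; then 5, Sc(OTf)3 (10 mol %), CH2Cl2, −78 °C; aqueous citric acid work-up
Reagents that add atoms: none
Why: Asymmetric conjugate reduction by a monovalent copper hydride (Buchwald-type) sets C4 and gives a regiodefined enol silane, which undergoes Mukaiyama aldol addition anti to the C4 substituent so that C5 is set trans to it; C7 comes from 5 and the carbinol epimers converge when C6 is oxidised.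

**Step 6**
Reactants: 12 (2R,3R)-2-[(2R)-1-hydroxy-2-isopropylpent-4-en-1-yl]-3-[(phenylthio)methyl]cyclopentan-1-one; 13 isopropenylmagnesium bromide
Product: 14 (1R,2R,3R)-2-[(2R)-1-hydroxy-2-isopropylpent-4-en-1-yl]-1-isopropenyl-3-[(phenylthio)methyl]cyclopentan-1-ol (both carbinol epimers)
Conditions: CeCl3 (4 equiv), 13 (4 equiv), THF, −78 °C
Reagents that add atoms: none
Why: Imamoto organocerium 1,2-addition: the weakly basic reagent adds without enolisation or retro-aldol and approaches the cyclopentanone anti to the adjacent C5 side chain, which sets the C1 tertiary alcohol cis to that chain and the isopropenyl group trans to it.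

**Step 7**
Reactants: 14 (1R,2R,3R)-2-[(2R)-1-hydroxy-2-isopropylpent-4-en-1-yl]-1-isopropenyl-3-[(phenylthio)methyl]cyclopentan-1-ol
Product: 15 (2R)-1-[(1S,2R,5R)-2-hydroxy-2-isopropenyl-5-[(phenylthio)methyl]cyclopentyl]-2-isopropylpent-4-en-1-one
Conditions: Dess–Martin periodinane (1.3 equiv), CH2Cl2, 0 → 25 °C
Reagents that add atoms: none
Why: Dess–Martin oxidation takes only the secondary carbinol (tertiary allylic alcohol and thioether are inert), merges both C6 epimers and leaves C5 in its stable configuration, with the acyl group trans to the C4 substituent and hydrogen-bonded to the cis C1 hydroxyl.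

**Step 8**
Reactants: 15 (2R)-1-[(1S,2R,5R)-2-hydroxy-2-isopropenyl-5-[(phenylthio)methyl]cyclopentyl]-2-isopropylpent-4-en-1-one
Product: 16 (3R,3aS,5R,8aR)-8a-hydroxy-5-isopropyl-8-methyl-3-[(phenylthio)methyl]-2,3,3a,5,6,8a-hexahydroazulen-4(1H)-one
Conditions: second-generation Grubbs catalyst RuCl2(=CHPh)(PCy3)(H2IMes) (10 mol %), toluene (0.002 M), 80 °C
Reagents that add atoms: none
Why: Ring-closing metathesis between the only two metathesis-active alkenes gives the trisubstituted C9=C10 alkene and the trans-fused bicycle, whose ring-fusion centres C1 and C5 were already set on the cyclopentane.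

**Step 9**
Reactants: 16 (3R,3aS,5R,8aR)-8a-hydroxy-5-isopropyl-8-methyl-3-[(phenylthio)methyl]-2,3,3a,5,6,8a-hexahydroazulen-4(1H)-one
Product: 18 (3aS,5R,8aR)-8a-hydroxy-5-isopropyl-8-methyl-3-methylene-2,3,3a,5,6,8a-hexahydroazulen-4(1H)-one, via sulfoxide 17 (not isolated)
Conditions: 30% H2O2 (1.1 equiv), (CF3)2CHOH, 25 °C; evaporate; then toluene, 110 °C
Reagents that add atoms: none
Why: Chemoselective sulfide-to-sulfoxide oxidation followed by thermal sulfoxide syn-elimination, whose only β-hydrogen is on C4, gives the exocyclic C4=C15 alkene regiospecifically under neutral conditions that do not move it into conjugation with the ketone.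

**Step 10**
Reactants: 18 (3aS,5R,8aR)-8a-hydroxy-5-isopropyl-8-methyl-3-methylene-2,3,3a,5,6,8a-hexahydroazulen-4(1H)-one; 19 angelic acid
Product: 21 (1R,5S,7R,9R,10S)-1,10-dihydroxy-6-oxoguai-4(15)-en-9-yl angelate, via epoxy alcohol 20 (not isolated)
Conditions: VO(acac)2 (5 mol %), t-BuOOH (1.1 equiv), CH2Cl2, 0 °C; then Ti(Oi-Pr)4 (1.5 equiv), 19 (3 equiv), 0 → 25 °C
Reagents that add atoms: tert-butyl hydroperoxide, CC(C)(C)OO
Why: Proposed new method: a one-flask hydroxyl-directed anti-hydroxy-acyloxylation of a tertiary cyclic allylic alcohol, in which the vanadium alkoxide of the C1 hydroxyl delivers the peroxide oxygen to the same (α) face of C9=C10 and the resulting epoxy alcohol, held as a bidentate alkoxide–epoxide chelate on tetravalent titanium, is opened by angelate at the distal secondary carbon C9 with inversion (C10 is quaternary and cannot undergo SN2), giving the 10α-hydroxyl and the 9β-angelate together; the closest known reactions are the vanadium/t-BuOOH epoxidation of allylic alcohols and the Ti(Oi-Pr)4-mediated C3-selective opening of primary 2,3-epoxy alcohols by carboxylic acids, neither shown in tandem, on a tertiary epoxy alcohol with a fully substituted C2, or with an α,β-unsaturated acid.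

**Compound list**

1 | (R)-4-benzyl-3-(3-methylbutanoyl)oxazolidin-2-one | O=C1OC[C@@H](Cc2ccccc2)N1C(=O)CC(C)C | starting material
2 | allyl bromide | C=CCBr | starting material
3 | (4R)-4-benzyl-3-[(2R)-2-isopropylpent-4-enoyl]oxazolidin-2-one | O=C1OC[C@@H](Cc2ccccc2)N1C(=O)[C@@H](C(C)C)CC=C | intermediate
4 | (R)-2-isopropylpent-4-en-1-ol | OC[C@@H](C(C)C)CC=C | intermediate
5 | (R)-2-isopropylpent-4-enal | O=C[C@@H](C(C)C)CC=C | intermediate
6 | 3-ethoxycyclopent-2-en-1-one | CCOC1=CC(=O)CC1 | starting material
7 | thioanisole (methyl phenyl sulfide) | CSc1ccccc1 | starting material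
8 | (phenylthio)methyllithium | [Li]CSc1ccccc1 | intermediate
9 | lithium 3-ethoxy-1-[(phenylthio)methyl]cyclopent-2-en-1-olate (racemic) | CCOC1=CC(O[Li])(CSc2ccccc2)CC1 | intermediate
10 | 3-[(phenylthio)methyl]cyclopent-2-en-1-one | O=C1C=C(CSc2ccccc2)CC1 | intermediate
11 | diethoxy(methyl){[(3R)-3-[(phenylthio)methyl]cyclopent-1-en-1-yl]oxy}silane | c1ccccc1SC[C@@H]1CCC(O[Si](C)(OCC)OCC)=C1 | intermediate
12 | (2R,3R)-2-[(2R)-1-hydroxy-2-isopropylpent-4-en-1-yl]-3-[(phenylthio)methyl]cyclopentan-1-one (ring substituents trans; both carbinol epimers) | c1ccccc1SC[C@@H]1CCC(=O)[C@H]1C(O)[C@@H](C(C)C)CC=C | intermediate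
13 | isopropenylmagnesium bromide | CC(=C)[Mg]Br | starting material
14 | (1R,2R,3R)-2-[(2R)-1-hydroxy-2-isopropylpent-4-en-1-yl]-1-isopropenyl-3-[(phenylthio)methyl]cyclopentan-1-ol (both carbinol epimers) | c1ccccc1SC[C@@H]1CC[C@](O)(C(C)=C)[C@H]1C(O)[C@@H](C(C)C)CC=C | intermediate
15 | (2R)-1-[(1S,2R,5R)-2-hydroxy-2-isopropenyl-5-[(phenylthio)methyl]cyclopentyl]-2-isopropylpent-4-en-1-one | c1ccccc1SC[C@@H]1CC[C@](O)(C(C)=C)[C@H]1C(=O)[C@@H](C(C)C)CC=C | intermediate
16 | (3R,3aS,5R,8aR)-8a-hydroxy-5-isopropyl-8-methyl-3-[(phenylthio)methyl]-2,3,3a,5,6,8a-hexahydroazulen-4(1H)-one; guaiane name (1R,4R,5S,7R)-1-hydroxy-15-(phenylthio)guai-9-en-6-one | c1ccccc1SC[C@@H]1CC[C@@]2(O)[C@H]1C(=O)[C@@H](C(C)C)CC=C2C | intermediate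
17 | (3R,3aS,5R,8aR)-8a-hydroxy-5-isopropyl-8-methyl-3-[(phenylsulfinyl)methyl]-2,3,3a,5,6,8a-hexahydroazulen-4(1H)-one (both sulfur epimers) | O=S(c1ccccc1)C[C@@H]1CC[C@@]2(O)[C@H]1C(=O)[C@@H](C(C)C)CC=C2C | intermediate
18 | (3aS,5R,8aR)-8a-hydroxy-5-isopropyl-8-methyl-3-methylene-2,3,3a,5,6,8a-hexahydroazulen-4(1H)-one; guaiane name (1R,5S,7R)-1-hydroxyguaia-4(15),9-dien-6-one | C=C1CC[C@@]2(O)[C@H]1C(=O)[C@@H](C(C)C)CC=C2C | intermediate
19 | angelic acid, (Z)-2-methylbut-2-enoic acid | OC(=O)/C(C)=C\C | starting material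
20 | (1R,5S,7R,9S,10S)-9,10-epoxy-1-hydroxyguai-4(15)-en-6-one (epoxide cis to the C1 hydroxyl) | C=C1CC[C@@]2(O)[C@H]1C(=O)[C@@H](C(C)C)C[C@H]3[C@]2(C)O3 | intermediate
21 | (1R,5S,7R,9R,10S)-1,10-dihydroxy-6-oxoguai-4(15)-en-9-yl angelate; (3aS,5R,7R,8S,8aR)-8,8a-dihydroxy-5-isopropyl-8-methyl-3-methylene-4-oxodecahydroazulen-7-yl (2Z)-2-methylbut-2-enoate | C=C1CC[C@@]2(O)[C@H]1C(=O)[C@@H](C(C)C)C[C@@H](OC(=O)/C(C)=C\C)[C@]2(C)O | target

**Step count and risks**

Total steps: 10. Longest linear sequence: 9 (steps 1, 2, 3, 5, 6, 7, 8, 9, 10); step 4 is the second branch.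

The three steps most likely to fail:

The one-flask epoxidation/angelate opening of step 10 is new. The titanium-templated attack at C9 may be slow on this hindered epoxy alcohol or divert to a semipinacol shift or to attack at C10. The fallback uses known chemistry, sets out from 18 and comes back at 21. Hydroxyl-directed syn-dihydroxylation with stoichiometric OsO4·TMEDA (CH2Cl2, −78 °C, hydrogen-bond delivery from the C1 hydroxyl, ethylenediamine work-up) gives the all-cis triol (1R,5S,7R,9S,10S)-1,9,10-trihydroxyguai-4(15)-en-6-one F1. Mitsunobu esterification of its only secondary hydroxyl with angelic acid 19 (PPh3, DIAD, toluene, 0 → 25 °C) then inverts C9 and gives 21.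

The ring-closing metathesis of step 8 must form a trisubstituted alkene next to a quaternary carbinol in a trans-fused seven-membered ring, with a thioether and a chelating β-hydroxy ketone present. The fallback sets out from 14 and comes back at 16. It moves the ring closure ahead of the oxidation: metathesis of diol 14 with the same ruthenium catalyst, where C6 is an sp3 carbinol and the side chain is more flexible, gives the bicyclic diol (3R,3aR,5R,8aR)-5-isopropyl-8-methyl-3-[(phenylthio)methyl]-1,2,3,3a,4,5,6,8a-octahydroazulene-4,8a-diol F2. Dess–Martin oxidation of its secondary carbinol gives 16.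

The organocerium addition of step 6 could lose facial selectivity if the free side-chain alkoxide delivers the reagent to its own face. The fallback sets out from 12 and comes back at 14. The side-chain hydroxyl is capped (Me3SiCl, imidazole, CH2Cl2) as (2R,3R)-2-[(2R)-2-isopropyl-1-(trimethylsilyloxy)pent-4-en-1-yl]-3-[(phenylthio)methyl]cyclopentan-1-one F3. Isopropenylcerium dichloride then adds under purely steric control to give (1R,2R,3R)-1-isopropenyl-2-[(2R)-2-isopropyl-1-(trimethylsilyloxy)pent-4-en-1-yl]-3-[(phenylthio)methyl]cyclopentan-1-ol F4, and aqueous citric acid in MeOH cleaves the silyl ether to return 14.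

**Further compounds**

F1 | step 10 | (1R,5S,7R,9S,10S)-1,9,10-trihydroxyguai-4(15)-en-6-one | C=C1CC[C@@]2(O)[C@H]1C(=O)[C@@H](C(C)C)C[C@H](O)[C@]2(C)O
F2 | step 8 | (3R,3aR,5R,8aR)-5-isopropyl-8-methyl-3-[(phenylthio)methyl]-1,2,3,3a,4,5,6,8a-octahydroazulene-4,8a-diol (both C4 carbinol epimers) | c1ccccc1SC[C@@H]1CC[C@@]2(O)[C@H]1C(O)[C@@H](C(C)C)CC=C2C
F3 | step 6 | (2R,3R)-2-[(2R)-2-isopropyl-1-(trimethylsilyloxy)pent-4-en-1-yl]-3-[(phenylthio)methyl]cyclopentan-1-one | c1ccccc1SC[C@@H]1CCC(=O)[C@H]1C(O[Si](C)(C)C)[C@@H](C(C)C)CC=C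
F4 | step 6 | (1R,2R,3R)-1-isopropenyl-2-[(2R)-2-isopropyl-1-(trimethylsilyloxy)pent-4-en-1-yl]-3-[(phenylthio)methyl]cyclopentan-1-ol | c1ccccc1SC[C@@H]1CC[C@](O)(C(C)=C)[C@H]1C(O[Si](C)(C)C)[C@@H](C(C)C)CC=C
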